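At late times both earlier runs had levelled off in target, although theta still held 19.2 % of its solid substrate at 5.00 min. That is what I held against your hunch, when you asked for a quick number, that more solid substrate would keep buying more target.

| flask | solid substrate | partner | remark | time |
|---|---|---|---|---|
| delta | 0.022 M | 0.091 M | run made earlier |  |
| theta | 0.53 M | 0.091 M | run made earlier |  |
| cedar | 0.015 M | 0.0910 M |  | 5.0 min |
| larch | 0.040 M | 0.0910 M |  | 5.0 min |
| birch | 0.12 M | 0.0910 M |  | 5.0 min |
| oak | 0.40 M | 0.0910 M |  | 5.0 min |

- delta (time / min: target / %, solid substrate / %): 0.417: 27.3, 16.9; 0.833: 48.3, 0.1; 1.33: 56.2, 0.3; 2.50: 59.7, 0; 5.00: 60.0, 0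
- theta (time / min: target / %, solid substrate / %): 0.417: 1.9, 72.2; 1.33: 2.8, 44.3; 2.50: 3.4, 30.1; 4.00: 2.9, 22.3; 5.00: 2.8, 19.2

(each reading ± 0.3 percentage points)

- percentages count the solid substrate that a species holds: one homo dimer counts as two
- solid, in amounts per volume of the solution: solid substrate
- the analysis behind the earlier runs scatters by 0.3 percentage points, standard deviation
- reactions considered so far: solid substrate <-> dissolved substrate; dissolved substrate + partner -> target; partner -> side product; target <-> isomer of the product; 2 solid substrate -> homo dimer
- at the start none of the solid substrate is in solution
- "hardly changes" means that all values lie within two and a half points (for a concentration: within two and a half percent of the largest)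
- a step back or a flat step of under half a percent of the largest counts as no turn

- [target] at the end for cedar, larch, birch, oak, in this order
- how that number moves from the first to the last of them (falls, then rises / falls all the way / rises, then falls / rises all the way / hardly changes)

I took the proportional case as the zero of my scale: each flask turns delta's final share of its charge into target.

share = 60.0 %

Against that I set the ceiling, the mean [target] read in theta from 2.50 min on, with solid substrate still present. Each reading carries a scatter of 0.3 percentage points.

ceiling = 0.0161 M

crossing charge = ceiling / share = 0.0268 M

Cedar's charge lay below the crossing, so I reckoned it proportionally: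

[target] = share × 0.015 M = 0.00900 M

Larch's charge lay above the crossing, and birch's and oak's were larger still, so I gave all of them 0.0161 M.

The forecast gave 0.0093 M, 0.015 M, 0.0156 M and 0.0158 M, a row that rises all the way, and said of theta: “Here dissolved substrate sits at saturation”. That differed from my reckoning: it stood higher at cedar and lower at larch.

The flasks gave 0.0102 M, 0.0160 M, 0.0161 M and 0.0161 M, a row that rises all the way, and the forecast held.

    solid substrate ⇌ dissolved substrate, rate k1*(cs1 - [dissolved substrate]) while solid is left; crystals form when [dissolved substrate] > cs1 (solubility = 25.0 mM, k = 0.0410 s⁻¹)
    dissolved substrate + partner → target (k = 0.638 L mol⁻¹ s⁻¹)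
    partner → side product (k = 0.0272 s⁻¹)
    target ⇌ isomer of the product (K = 0.111, k = 0.136 s⁻¹)
    2 solid substrate → homo dimer (k = 0.0129 L mol⁻¹ s⁻¹)

Oak ended at 1.00 times the ceiling, and birch at 1.00 times it, with 37.5 % of birch's charge still solid at 5.00 min and its limiting reagent, partner, at 0 %. In cedar, partner's half-life by passing into side product alone was 0.42 min, shorter than the 1.9 min by the step to target at 0.368 min, and the ratio of those two rates of use went from 4.6 then to 12 at 5.00 min.

Readings and results are simulated with made-up constants.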